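A plain first-order conversion of starting material into target, at fixed temperature, cannot speed up as it goes on. Yet in Friday's closed flask target and isomer of the product together reach 24.3% of the charge at 8.00 min and 76.2% at 15.0 min, so the second interval runs faster than the first. I read this as autocatalysis, with target breeding target.

| flask | starting material | target | protic impurity | remark | time |
|---|---|---|---|---|---|
| Friday's | 0.050 M | 1 mM | 0.015 M | run made earlier |  |
| Saturday's | 0.070 M | 1 mM | 0.015 M | run made earlier |  |
| Thursday's | 0.11 M | 1 mM | 0.015 M | run made earlier |  |
| north-east | 0.050 M | 1.00 mM | 0.0150 M | one stirred flow tank at steady state, fed with the mixture as stated, mean residence time 3.0 h |  |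
| north-west | 0.050 M | 1.00 mM | 0.0150 M | a tube with plug flow, the mixed feed as stated, residence time 3.0 h | 3.0 h |
| south | 0.050 M (fed, over 2.40 h) | 1.00 mM | 0.0150 M | all but starting material at the start; starting material goes in evenly over 2.40 h, the run ends at 3.0 h | 3.0 h |
| south-east | 0.050 M | 1.00 mM | 0.0150 M | everything together in a closed stirred flask, run for 3.0 h | 3.0 h |

| run | time / min | target / % | isomer of the product / % |
|---|---|---|---|
| Friday's | 8.00 | 23.1 | 1.2 |
| Friday's | 15.0 | 67.2 | 9.0 |
| Friday's | 30.0 | 64.1 | 34.5 |
| Friday's | 60.0 | 32.3 | 66.4 |
| Friday's | 120 | 8.8 | 89.6 |
| Saturday's | 10.0 | 60.1 | 4.7 |
| Saturday's | 25.0 | 68.2 | 30.9 |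
| Saturday's | 50.0 | 38.7 | 60.0 |
| Saturday's | 80.0 | 19.2 | 79.7 |
| Saturday's | 120 | 7.5 | 91.6 |
| Thursday's | 20.0 | 71.8 | 26.8 |
| Thursday's | 40.0 | 45.1 | 53.6 |
| Thursday's | 60.0 | 28.4 | 70.8 |
| Thursday's | 80.0 | 18.5 | 80.9 |
| Thursday's | 120 | 7.1 | 91.0 |

(readings scatter by 0.5 percentage points)

- percentages count the starting material that a species holds: one side product counts as two
- the stated concentrations are those of everything mixed, before any reaction; amounts are the same in each set-up
- the feed brings no volume worth counting
- the earlier runs were made in a closed, stirred flask

- the set-up with the highest share of target in all that became target or isomer of the product or side product, at the outlet or at the end ("none" if the first two lie within 2 percentage points) (north-east / north-west / south / south-east / none)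
- share of target in all that became target or isomer of the product or side product, at the outlet or at the end, north-east
- share of target in all that became target or isomer of the product or side product, at the outlet or at the end, north-west
- share of target in all that became target or isomer of the product or side product, at the outlet or at the end, south
- share of target in all that became target or isomer of the product or side product, at the outlet or at the end, south-east

*What happens to target once it is formed?* On Thursday's run it falls from 71.8% at 20.0 min to 7.1% at 120 min, while the isomer of the product takes it up. Taken as an exponential, this gives the loss constant 0.0231 min⁻¹, a reading. Multiplied by the time, it gives the Damköhler number, 4.16.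

*The closed flask?* Integrating the loss from Friday's last reading gives 2.20% at 3.0 h. Each slice of the tube has the same history.

*The tank?* At steady state the isomer of the product leaves as fast as the loss makes it, so isomer over target equals the Damköhler number however target arises. My share is 19.4%.

*Can the tank go out?* Friday's logit slope gives a growth rate 0.329 min⁻¹ at full charge, which is larger than washout plus loss. So by this estimate it stays lit, with about 8.71% of the charge left as starting material.

*The fed flask?* If dosed material converted at once, the share would be 12.6%.

*But conversion lags, and that is the weak spot.* Later birth raises this floor, and an average delay of 18.7 min would bring the fed flask level with the tank. I commit to the tank, with the fed flask between the two.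

The forecast also names north-east: 19.4%, 2.2%, 16.7% and 2.2% in the order asked, with “Batch and plug flow are equivalent”. Its fed value stands above my floor.

The result is north-east, at 19.4%, with 2.20%, 16.7% and 2.20% for the others.

    starting material → target (k = 3.80 × 10⁻⁴ min⁻¹)
    target ⇌ isomer of the product (K = 680, k = 0.0230 min⁻¹)
    starting material + protic impurity → quenched substrate (k = 0.160 L mol⁻¹ min⁻¹)
    starting material + target → side product (k = 0.0340 L mol⁻¹ min⁻¹)
    starting material + target → 2 target (k = 7.20 L mol⁻¹ min⁻¹)

The tank holds starting material at 0.00385 M, which is 7.71% of the charge. Put to use on the fed flask, the loss constant turns the distance from floor to result into an average delay of 12.2 min. In that flask, starting material peaks at 0.0113 M, or 22.6% of the charge.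

(Readings and results stem from a simulated flask for substances that don't exist, and the scatter is random.)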